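- At early times the runs nearly agree on one thing: the share of starting material lost changes by only a few points across the charges. The zeta run, charged at 0.13 M, keeps 71.0% at 80.0 s, and the theta run, charged at 0.82 M, keeps 74.0%. From zeta I read a first-order constant of 0.00428 s⁻¹.

- Target behaves differently. In theta it reaches 4.8% at 50.0 s, then reads 4.1% at 80.0 s, so something consumes it. I let starting material do this: target is made at k_make c_A c_B and lost at k_loss c_A c_P. Then c_A cancels from the comparison, and target stops rising when c_B/c_P equals k_loss/k_make.

- I call this number the turning ratio (a selectivity factor). At the theta peak, target stands at 0.0394 M. Each target took one partner, so at most 0.0556 M of partner remains. The turning ratio, as read, is therefore at most 1.41.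

| flask | starting material | partner | second substrate | remark | time |
|---|---|---|---|---|---|
| zeta | 0.13 M | 0.095 M | 0.50 M | run made earlier |  |
| beta | 0.27 M | 0.095 M | 0.50 M | run made earlier |  |
| theta | 0.82 M | 0.095 M | 0.50 M | run made earlier |  |
| teal | 0.10 M | 0.0950 M | 0.500 M |  | 2.0 min |
| amber | 0.20 M | 0.0950 M | 0.500 M |  | 2.0 min |
| blue | 0.40 M | 0.0950 M | 0.500 M |  | 2.0 min |
| green | 0.80 M | 0.0950 M | 0.500 M |  | 2.0 min |

| run | time / s | target / % | starting material / % |
|---|---|---|---|
| zeta | 10.0 | 2.3 | 95.2 |
| zeta | 15.0 | 4.5 | 93.4 |
| zeta | 40.0 | 8.3 | 83.6 |
| zeta | 80.0 | 13.7 | 71.0 |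
| beta | 10.0 | 2.3 | 95.1 |
| beta | 15.0 | 3.5 | 93.7 |
| beta | 40.0 | 7.4 | 83.6 |
| beta | 80.0 | 10.8 | 71.3 |
| theta | 10.0 | 1.9 | 95.3 |
| theta | 30.0 | 4.0 | 88.0 |
| theta | 50.0 | 4.8 | 82.3 |
| theta | 80.0 | 4.1 | 74.0 |

(standard deviation of a reading: 0.3 percentage points)

- "hardly changes" means that all values lie within two and a half points (for a concentration: within two and a half percent of the largest)

- amount of target at the end, in percent of the starting material charged for teal, amber, blue, green, in this order
- the course of these numbers from the first flask to the last (falls all the way / rises, then falls / falls, then rises / rises all the way / hardly changes)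

- For teal, I reckon 0.0402 M of starting material lost by 2.0 min. Zeta made 47.2% of its loss into target, so I expect 0.0190 M, or 19.0% of the charge. Even if each starting material lost took one partner, c_B/c_P would be 2.89, larger than the turning ratio, so teal is still gaining target.

- For green, the charge is close to theta's and the partner charge is the same. Its time of 2.0 min is longer than the 80.0 s at which theta had already turned. I therefore expect green below 4.1%.

- The forecast gives 18.5%, 14.8%, 9.2% and 2.9%, so falls all the way, with “attack on target, at about the same rate constant as on partner”. Its teal value lies slightly below my own, and its green value agrees with my limit.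

The flasks give 18.4%, 14.5%, 9.01% and 3.37%: falls all the way.

    starting material + partner → target (k = 0.0290 M⁻¹ s⁻¹)
    starting material + target → side product (k = 0.0226 M⁻¹ s⁻¹)
    starting material + second substrate → cross product (k = 0.00385 M⁻¹ s⁻¹)
    second substrate + partner → second product (k = 0.00359 M⁻¹ s⁻¹)

In teal at 2.00 min, target is made 4.11 times faster than it is used up, each step taken net. The constants put the turning ratio k_loss/k_make at 0.779, under the bound of 1.41 read from theta. In teal at 2.00 min, c_B/c_P stands at 3.20, above that turning ratio, and teal's target rises from 12.0% at 1.00 min to 18.4% at 2.00 min. In green the same quotient at 2.00 min is 0.311, below the turning ratio, and green's target drops from 4.68% at 1.00 min to 3.37% at 2.00 min.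

All runs come from a simulation with made-up constants, and the scatter is random.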